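## Analysis of the target

The target is a bicyclic labdane of the enantio series (labdane numbering C1–C20 is used throughout): a trans-fused decalin (ring A: C1–C5 and C10; ring B: C5–C10) whose C9 carries, through C11 and C12, a 2-substituted buta-1,3-diene (C13(=C16)–C14=C15). Six stereocentres (4S,5S,6R,8S,9S,10R) are contiguous. The angular methyl C20 and the C19 methyl on C4 are syn and 1,3-diaxial, while the C18 hydroxymethyl group is equatorial and lies on the face of H5. The C9 chain, the C6 acetoxy group and the C8 hydroxyl are equatorial, and the C17 methyl is axial and syn to C20. The sensitive groups are the diene (acid, dienophiles, dissolving metals, light), the tertiary C8 carbinol (dehydration, and C7–C8 retro-aldol cleavage while C6 is a ketone), and a secondary acetate next to a free primary alcohol (acyl shift from O6 to O18), so three hydroxyls must be told apart. The difficulties are two quaternary carbons (C4, C10) flanking C5, a C8 carbinol in the less stable orientation (methyl axial), an equatorial C6 alcohol that hydride reagents do not deliver, and the relay of absolute configuration from C4 to C10. The strategy rests on one feature: C6 and C8 are oxygenated carbons joined through C5–C10–C9, with C7 between them and C17 on C8, so ring B is the aldol condensation product of a 1,5-diketone whose carbonyls are the two acetyl groups of a 3-substituted pentane-2,4-dione. The bonds C5–C6 and C9–C10 are then those of a [2+2] photoadduct of the dione enol across a C5=C10 alkene of ring A, and the C18 oxygen on C4, next to C5, is a handle by which the enol oxygen can be held.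

## Retrosynthetic reasoning

25 to 23. The last operations only adjust the hydroxyls: the C18 silyl ether of 24 is removed last, and 24 comes from 23 by acylating the only secondary hydroxyl. C18 must stay protected until the acetate is in place, because a free primary alcohol would be acylated first.

23 to 19. The diene is cut at C13=C16 and C14=C15, which removes the two terminal methylene carbons and leaves alkyne 22; an enyne cross-metathesis rebuilds them in one step. The diene is made late because it would survive neither the photochemical nor the dissolving-metal step. Cutting C13≡C14 of 22 leads to aldehyde 20, which exists as lactol 21 with the C8 hydroxyl, and this comes from triol 19 by oxidation of its only unhindered primary alcohol.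

19 to 15. The equatorial C6 carbinol is traced to ketone 18 (a thermodynamic reduction is required; the same step uncovers the C13 alcohol). The C8 carbinol is traced through epoxy ketone 17 to enone 16, the silyl ether of 15. Ring B cannot simply be left at the ketol stage 14, because a reversible aldol would put C17 equatorial; dehydration to the enone and re-oxygenation from the face anti to C20 gives the required axial C17.

15 to 11 (key disconnection). C7–C8 is cut as an aldol condensation, giving 1,5-diketone 13. Re-joining C6–C9 turns 13 into a cyclobutanol (the forward direction is a strain-driven retro-aldol), and cutting C5–C6 and C9–C10 of that cyclobutane as a [2+2] photocycloaddition gives 11. These cuts send all of ring B outside ring A to a five-carbon dione that already carries the side chain, and they leave a ring A alkene with only the C4 stereocentre. The forward reaction must join the oxygen-bearing enol carbon to C5 and the central carbon to C10, on the face of C18, and the aldol must then run from C7 to C8. A free enol would have little reason to do the first two: methyl and oxymethyl on C4 differ little in size, and electron-rich alkenes usually bond their more substituted carbon to the oxygen-bearing enol carbon, which is the wrong way here. Therefore the enol oxygen and O18 are joined through one diisopropylsilylene unit, which serves at once as the silyl protecting group of the ring A carbinol and of the enol.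

11 to 6 and 9. The two Si–O bonds are cut, giving ring A alcohol 6 and dione 9, the two convergent fragments.

9 to 7 and 8. The C9–C11 bond is cut (C-alkylation of 7 by 8). The C13 oxygen is a benzyl ether because it is transparent above 290 nm, inert to fluoride and base, and leaves in the metal–ammonia step without a step of its own.

6 to 1. The alcohol comes from ester 5, whose C5–H comes from enol triflate 4 of ketone 3. The C20 methyl of 3 and the C19 methyl of 2 are introduced by two C-methylations of β-keto ester 1, the first enantioselective. The C4 centre is made first, where it is simplest, and the ketone then serves twice: it brings in C20 and it fixes the alkene position, since only one side can enolize.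

## Alternatives that were turned down

Alternative 1: Cut C5–C10 and C8–C9 in an intramolecular Diels–Alder reaction, with ring A closed at the same time through the C1–C3 tether. The open-chain triene A2 (malonate at C4, 2-silyloxydiene C5–C8, E-enal C9=C10) would be folded into decalin A1 by the oxazaborolidinium salt from (S)-3,3-diphenyl-1-(2-methylphenyl)tetrahydro-1H,3H-pyrrolo[1,2-c][1,3,2]oxazaborole and HNTf2. In its favour, two rings and four stereocentres (C5, C8, C9, C10) form in one thermal step, and the C9/C10 relationship is encoded in the alkene geometry; on this point it is stronger than the chosen route, which sets C9 only in the aldol stage. Against it for this target: C4 arrives as a symmetric malonate, so C18 and C19 must be differentiated afterwards (one ester to CH3, the diastereotopic one to CH2OH, several steps of uncertain selectivity). A β,β-disubstituted enal is also a poor dienophile for such catalysts, C8 arrives as C–H so the C8 oxygen still has to go through the 7-en-6-one, and C11 arrives as an aldehyde that needs the whole diene chain. The chosen strategy fixes C4 first and unambiguously and reaches the same enone with the side chain in place.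

Alternative 2: Cut C7–C8 and C9–C10 in an intermolecular Diels–Alder reaction of the achiral ring A silyloxydiene A4 with but-2-ynal A5 under the same boron catalyst, giving A3. In its favour: convergent, simple achiral partners, no photochemistry, one catalyst-controlled quaternary centre, C17 and C11 delivered directly. Against it: the diene terminus C10 is fully substituted and the diene is twisted by the neighbouring malonate carbon, so a weakly activated ynal must form a quaternary centre intermolecularly. Only C10 is set; C4 (again a malonate), C5 and C9 all have to be set later on a cross-conjugated diene, which costs more steps than it saves. The chosen route relays C4 to C10 and sets C5 and C9 in the ring-forming step.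

Alternative 3: Cut C4–C5 and C9–C10 in a radical bicyclization. Cp2TiCl (trivalent titanium, from Cp2TiCl2 and Mn) would open the oxirane of epoxy diene A7 to the C4 radical, which closes both rings and ends as the 8(17)-alkene A6. In its favour: it is the most direct plan and a known reaction class. Both rings, the 18-hydroxyl, the C6 oxygen and a handle for the C8 carbinol arrive together; on step economy it is stronger than the chosen route. Against it: the C4 radical is planar, so the oxirane configuration is lost and the C18/C19 arrangement depends only on folding. The single controlling stereocentre is the C6 silyloxy carbon, which must direct the whole cascade, and bicyclizations ending in an exocyclic alkene are usually moderate in efficiency and regiochemistry. The chosen strategy offers a C4 centre made by a robust asymmetric alkylation and a covalent relay to C10.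

Key step: step 8

Remark: the phase-transfer catalyst in step 1 is used as whichever antipode gives the S ester 2; the choice has to be settled on the first run.

## Route

Step 1
Reactants: 1 tert-butyl 2-oxocyclohexane-1-carboxylate
Product: 2 tert-butyl (1S)-1-methyl-2-oxocyclohexane-1-carboxylate
Conditions: MeI, 4,4-dibutyl-2,6-bis(3,4,5-trifluorophenyl)-4,5-dihydro-3H-dinaphtho[2,1-c:1',2'-e]azepinium bromide (1 mol%; enantiomer chosen for the S ester), powdered K2CO3, toluene, −20 °C
Reagents that add atoms: iodomethane, CI
Why: Phase-transfer asymmetric alkylation: the β-keto ester enolate is methylated inside the chiral ammonium ion pair, which sets the quaternary C4 centre (C19 methyl, ester as future C18). The bulky tert-butyl ester should sharpen the facial discrimination.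

Step 2
Reactants: 2 tert-butyl (1S)-1-methyl-2-oxocyclohexane-1-carboxylate
Product: 3 tert-butyl (1S)-1,3-dimethyl-2-oxocyclohexane-1-carboxylate (both C3 epimers)
Conditions: LiN(iPr)2, THF, −78 °C; MeI, −78 → 0 °C
Reagents that add atoms: iodomethane, CI
Why: Kinetic enolate alkylation; only the CH2 side of the ketone can enolize, so the methyl (C20) enters at the future C10. The new centre becomes sp2 in step 3, so its configuration is irrelevant.

Step 3
Reactants: 3 tert-butyl (1S)-1,3-dimethyl-2-oxocyclohexane-1-carboxylate
Product: 4 tert-butyl (1S)-1,3-dimethyl-2-{[(trifluoromethyl)sulfonyl]oxy}cyclohex-2-ene-1-carboxylate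
Conditions: KN(SiMe3)2, THF, −78 → 0 °C; PhNTf2, −78 °C → rt
Reagents that add atoms: N-phenylbis(trifluoromethanesulfonimide), O=S(=O)(N(c1ccccc1)S(=O)(=O)C(F)(F)F)C(F)(F)F
Why: Enol triflate formation; the only remaining α-hydrogen is the methine at the methyl-bearing carbon, so the C5=C10 position of the double bond is unambiguous.

Step 4
Reactants: 4 tert-butyl (1S)-1,3-dimethyl-2-{[(trifluoromethyl)sulfonyl]oxy}cyclohex-2-ene-1-carboxylate
Product: 5 tert-butyl (1S)-1,3-dimethylcyclohex-2-ene-1-carboxylate
Conditions: Pd(OAc)2 (5 mol%), PPh3, HCO2H, Bu3N, DMF, 60 °C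
Reagents that add atoms: none
Why: Palladium-catalysed formate reduction of an enol triflate (oxidative addition to zerovalent palladium, formate exchange, loss of CO2, reductive elimination) replaces OTf by H. 2-Methyl-6,6-disubstituted cyclohexenyl triflates are standard substrates, and the ester and the C4 centre are not touched.

Step 5
Reactants: 5 tert-butyl (1S)-1,3-dimethylcyclohex-2-ene-1-carboxylate
Product: 6 [(1S)-1,3-dimethylcyclohex-2-en-1-yl]methanol (ring A alkene: C4 stereocentre, C5=C10, free C18 hydroxyl)
Conditions: LiAlH4, THF, 0 °C → reflux
Reagents that add atoms: none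
Why: Hydride reduction of the hindered ester to the neopentyl primary alcohol; the trisubstituted alkene is inert.

Step 6
Reactants: 7 pentane-2,4-dione; 8 benzyl 3-bromopropyl ether
Product: 9 3-[3-(benzyloxy)propyl]pentane-2,4-dione
Conditions: K2CO3, NaI (cat.), acetone, reflux
Reagents that add atoms: none
Why: C-alkylation of the potassium enolate of the 1,3-dione by the iodide formed in situ (Finkelstein exchange); this attaches C11–C13 to the future C9.

Step 7
Reactants: 6 [(1S)-1,3-dimethylcyclohex-2-en-1-yl]methanol; 9 3-[3-(benzyloxy)propyl]pentane-2,4-dione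
Product: 11 3-[3-(benzyloxy)propyl]-4-{[{[(1S)-1,3-dimethylcyclohex-2-en-1-yl]methoxy}di(propan-2-yl)silyl]oxy}pent-3-en-2-one (enol ether isomers), via chlorosilane 10 (not isolated)
Conditions: iPr2SiCl2, Et3N, 4-(dimethylamino)pyridine (cat.), CH2Cl2, 0 °C; then 9, Et3N, rt → 40 °C
Reagents that add atoms: dichlorodi(propan-2-yl)silane, CC(C)[Si](Cl)(Cl)C(C)C
Why: Stepwise substitution at a hindered dichlorosilane: the primary alcohol replaces one chloride (the isopropyl groups stop the reaction there), then the enolizable dione is O-silylated to the β-silyloxy enone. The dione is symmetric, so either acetyl oxygen gives the same compound, and the two enol ether isomers interconvert on irradiation.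

Step 8
Reactants: 11 3-[3-(benzyloxy)propyl]-4-{[{[(1S)-1,3-dimethylcyclohex-2-en-1-yl]methoxy}di(propan-2-yl)silyl]oxy}pent-3-en-2-one
Product: 15 13-(benzyloxy)-18-hydroxy-14,15,16-trinor-ent-labd-7-en-6-one (trans-fused, C9 chain equatorial), via tethered cyclobutane 12 (not isolated), via 1,5-diketone 13 (not isolated), via ketol 14 (not isolated)
Conditions: hν (≥290 nm, Pyrex), degassed MeCN (5 mM), rt; then Bu4NF, THF, 0 °C → rt; then KOH, MeOH, rt → 45 °C
Reagents that add atoms: none
Why: Proposed new method: excitation of the β-silyloxy enone (the O-silylated enol of dione 9) gives a triplet that can reach the C5=C10 alkene only through the O–Si–O link to C18, so the oxygen-bearing enol carbon C6 bonds to C5 (seven-membered siladioxepane, cis-fused on the C18 face) and the resulting tertiary 1,4-diradical closes C9–C10 to cyclobutane 12, the closest known reaction types being the de Mayo reaction of pentane-2,4-dione enols and of O-silyl or O-acyl enol derivatives of 1,3-diones with alkenes, and silicon-tethered [2+2] photocycloadditions of dialkoxysilanes. Fluoride then frees the cyclobutanol, whose strain-driven retro-aldol breaks C6–C9 to 1,5-diketone 13, and hydroxide closes ring B by a 6-(enolendo)-exo-trig aldol of the C7 methyl enolate onto the C8 ketone (ketol 14) followed by E1cB dehydration. Three selectivities are needed: the orientation (C6 to C5, C9 to C10) and the face are both secured by the linker, which starts at C18 on C4 next to C5 and so holds C6 over C5 on the face anti to the C19 methyl, fixing quaternary C10 relative to C4. The aldol direction is secured because the alternative (C17 enolate onto the C6 ketone) attacks a carbonyl buried between the quaternary C4 and C10 and would place a vinylic methyl against the C4 substituents. C5, alpha to the C6 carbonyl, should equilibrate to the trans ring fusion, and C9 should emerge with the chain equatorial from the reversible, chair-like ketol stage, so base contact is kept short to avoid later epimerization at this gamma position.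

Step 9
Reactants: 15 13-(benzyloxy)-18-hydroxy-14,15,16-trinor-ent-labd-7-en-6-one
Product: 16 13-(benzyloxy)-18-[(tert-butyldimethylsilyl)oxy]-14,15,16-trinor-ent-labd-7-en-6-one
Conditions: TBSCl, imidazole, DMF, rt
Reagents that add atoms: tert-butyl(chloro)dimethylsilane, CC(C)(C)[Si](C)(C)Cl
Why: Silylation of the only hydroxyl; C18 now stays masked until the acetate is in place.

Step 10
Reactants: 16 13-(benzyloxy)-18-[(tert-butyldimethylsilyl)oxy]-14,15,16-trinor-ent-labd-7-en-6-one
Product: 17 13-(benzyloxy)-18-[(tert-butyldimethylsilyl)oxy]-7,8-epoxy-14,15,16-trinor-ent-labdan-6-one (epoxide oxygen anti to C20)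
Conditions: 30% H2O2, aq. NaOH, MeOH, 0 °C → rt
Reagents that add atoms: hydrogen peroxide, OO
Why: Weitz–Scheffer nucleophilic epoxidation: hydroperoxide adds to C8 on the face away from the axial C20 methyl and the enolate closes on oxygen. This sets C7 and C8 with the oxygen anti to C20 and pushes C17 into the axial position.

Step 11
Reactants: 17 13-(benzyloxy)-18-[(tert-butyldimethylsilyl)oxy]-7,8-epoxy-14,15,16-trinor-ent-labdan-6-one
Product: 18 13-(benzyloxy)-18-[(tert-butyldimethylsilyl)oxy]-8-hydroxy-14,15,16-trinor-ent-labdan-6-one (8-OH equatorial, C17 axial)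
Conditions: SmI2, THF/MeOH, −90 °C
Reagents that add atoms: none
Why: Reductive opening of an α,β-epoxy ketone by SmI2: the ketyl expels the α-oxygen, so only the C7–O bond breaks and C8 keeps its configuration. Low temperature and in situ protonation suppress β-elimination.

Step 12
Reactants: 18 13-(benzyloxy)-18-[(tert-butyldimethylsilyl)oxy]-8-hydroxy-14,15,16-trinor-ent-labdan-6-one
Product: 19 18-[(tert-butyldimethylsilyl)oxy]-14,15,16-trinor-ent-labdane-6,8,13-triol (6-OH and 8-OH equatorial)
Conditions: Li, NH3(l), THF, t-BuOH (2 equiv), −78 → −33 °C; then NH4Cl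
Reagents that add atoms: none
Why: Dissolving-metal reduction: the ketyl/carbanion is protonated to the thermodynamically preferred equatorial C6 alcohol (the axial epimer would be syn-diaxial to C17 and C20, and it is the one hydride reagents give). The same electrons cleave the benzyl ether (Birch-type debenzylation) while the silyl ether survives.

Step 13
Reactants: 19 18-[(tert-butyldimethylsilyl)oxy]-14,15,16-trinor-ent-labdane-6,8,13-triol
Product: 21 18-[(tert-butyldimethylsilyl)oxy]-8,13-epoxy-14,15,16-trinor-ent-labdane-6,13-diol (lactol, both anomers), via hydroxy aldehyde 20 (not isolated)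
Conditions: 2,2,6,6-tetramethylpiperidin-1-oxyl (TEMPO, 10 mol%), PhI(OAc)2 (1.1 equiv), CH2Cl2, rt
Reagents that add atoms: none
Why: Oxoammonium oxidation is selective for the unhindered primary alcohol over the secondary C6 and tertiary C8 hydroxyls. Aldehyde 20 closes onto the C8 hydroxyl to the six-membered lactol, and one equivalent of oxidant should stop before the lactone.

Step 14
Reactants: 21 18-[(tert-butyldimethylsilyl)oxy]-8,13-epoxy-14,15,16-trinor-ent-labdane-6,13-diol
Product: 22 18-[(tert-butyldimethylsilyl)oxy]-15,16-dinor-ent-labd-13-yne-6,8-diol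
Conditions: dimethyl (1-diazo-2-oxopropyl)phosphonate, K2CO3, MeOH, rt → 40 °C
Reagents that add atoms: dimethyl (1-diazo-2-oxopropyl)phosphonate, COP(=O)(OC)C(=[N+]=[N-])C(C)=O
Why: Seyferth–Gilbert homologation with the Ohira–Bestmann reagent: the lactol reacts through its open aldehyde form 20 and the diazo carbon becomes C14. Carbonate in methanol tolerates the free hydroxyls and the silyl ether.

Step 15
Reactants: 22 18-[(tert-butyldimethylsilyl)oxy]-15,16-dinor-ent-labd-13-yne-6,8-diol
Product: 23 18-[(tert-butyldimethylsilyl)oxy]-ent-labda-13(16),14-diene-6,8-diol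
Conditions: ethylene (1 atm), second-generation Grubbs catalyst RuCl2(=CHPh)(PCy3)(1,3-dimesitylimidazolidin-2-ylidene) (5 mol%), toluene, 80 °C
Reagents that add atoms: ethene, C=C
Why: Ethylene–alkyne cross enyne metathesis: the ruthenium methylidene adds to the terminal alkyne and the vinylcarbene turns over with ethylene, giving the 2-substituted buta-1,3-diene (C15 and C16 from ethylene). No stereocentre is involved and free hydroxyls are tolerated.

Step 16
Reactants: 23 18-[(tert-butyldimethylsilyl)oxy]-ent-labda-13(16),14-diene-6,8-diol
Product: 24 18-[(tert-butyldimethylsilyl)oxy]-8-hydroxy-ent-labda-13(16),14-dien-6-yl acetate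
Conditions: Ac2O, pyridine, 4-(dimethylamino)pyridine (cat.), CH2Cl2, rt
Reagents that add atoms: acetic anhydride, CC(=O)OC(C)=O
Why: Nucleophile-catalysed acylation of the secondary equatorial C6 alcohol; the tertiary C8 alcohol does not react under these conditions and C18 is still silylated.

Step 17
Reactants: 24 18-[(tert-butyldimethylsilyl)oxy]-8-hydroxy-ent-labda-13(16),14-dien-6-yl acetate
Product: 25 8,18-dihydroxy-ent-labda-13(16),14-dien-6-yl acetate (target; 6-OAc and 8-OH equatorial, C17 axial, C18 equatorial)
Conditions: HF·pyridine, pyridine, THF, 0 °C → rt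
Reagents that add atoms: none
Why: Fluoride cleavage of the primary silyl ether under buffered, slightly acidic conditions; this avoids the acetate shift to O18 that basic fluoride could cause and spares the diene and the tertiary alcohol.

## Compound list

1 | tert-butyl 2-oxocyclohexane-1-carboxylate | O=C1CCCCC1C(=O)OC(C)(C)C | starting material
2 | tert-butyl (1S)-1-methyl-2-oxocyclohexane-1-carboxylate | O=C1[C@@](C)(C(=O)OC(C)(C)C)CCCC1 | intermediate
3 | tert-butyl (1S)-1,3-dimethyl-2-oxocyclohexane-1-carboxylate (C3 epimers) | O=C1[C@@](C)(C(=O)OC(C)(C)C)CCCC1C | intermediate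
4 | tert-butyl (1S)-1,3-dimethyl-2-{[(trifluoromethyl)sulfonyl]oxy}cyclohex-2-ene-1-carboxylate | CC1=C(OS(=O)(=O)C(F)(F)F)[C@@](C)(C(=O)OC(C)(C)C)CCC1 | intermediate
5 | tert-butyl (1S)-1,3-dimethylcyclohex-2-ene-1-carboxylate | CC1=C[C@@](C)(C(=O)OC(C)(C)C)CCC1 | intermediate
6 | [(1S)-1,3-dimethylcyclohex-2-en-1-yl]methanol (ring A alkene) | CC1=C[C@@](C)(CO)CCC1 | intermediate
7 | pentane-2,4-dione | CC(=O)CC(C)=O | starting material
8 | benzyl 3-bromopropyl ether | BrCCCOCc1ccccc1 | starting material
9 | 3-[3-(benzyloxy)propyl]pentane-2,4-dione | CC(=O)C(CCCOCc1ccccc1)C(C)=O | intermediate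
10 | chloro{[(1S)-1,3-dimethylcyclohex-2-en-1-yl]methoxy}di(propan-2-yl)silane | CC1=C[C@@](C)(CO[Si](Cl)(C(C)C)C(C)C)CCC1 | intermediate (not isolated)
11 | 3-[3-(benzyloxy)propyl]-4-{[{[(1S)-1,3-dimethylcyclohex-2-en-1-yl]methoxy}di(propan-2-yl)silyl]oxy}pent-3-en-2-one (enol ether isomers) | CC1=C[C@@](C)(CO[Si](C(C)C)(C(C)C)OC(C)=C(CCCOCc2ccccc2)C(C)=O)CCC1 | intermediate
12 | tethered photoadduct: cyclobutane C5–C6–C9–C10 cis-fused to ring A on the C18 face; C6 bears the C7 methyl and the oxygen bound through Si(iPr)2 to O18; C9 bears acetyl and 3-(benzyloxy)propyl (C9 not fixed) | C[C@@]12CCC[C@](C)(CO[Si](C(C)C)(C(C)C)O3)[C@@H]1[C@@]3(C)C2(CCCOCc4ccccc4)C(C)=O | intermediate (not isolated)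
13 | 1,5-diketone: ring A with acetyl (C6, C7) on C5 and, on C10, the C20 methyl and the 1-acetyl-4-(benzyloxy)butyl group (C9); acetyl and C9 cis on the C18 face; C18 hydroxyl free; C9 epimers | CC(=O)[C@H]1[C@@](C)(CO)CCC[C@@]1(C)C(CCCOCc2ccccc2)C(C)=O | intermediate (not isolated)
14 | 13-(benzyloxy)-8,18-dihydroxy-14,15,16-trinor-ent-labdan-6-one (ketol; mixture at C5, C8, C9) | C[C@@]12CCC[C@](C)(CO)C1C(=O)CC(C)(O)C2CCCOCc3ccccc3 | intermediate (not isolated)
15 | 13-(benzyloxy)-18-hydroxy-14,15,16-trinor-ent-labd-7-en-6-one | c1ccccc1COCCC[C@H]2[C@]3(C)CCC[C@](C)(CO)[C@H]3C(=O)C=C2C | intermediate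
16 | 13-(benzyloxy)-18-[(tert-butyldimethylsilyl)oxy]-14,15,16-trinor-ent-labd-7-en-6-one | c1ccccc1COCCC[C@H]2[C@]3(C)CCC[C@](C)(CO[Si](C)(C)C(C)(C)C)[C@H]3C(=O)C=C2C | intermediate
17 | 13-(benzyloxy)-18-[(tert-butyldimethylsilyl)oxy]-7,8-epoxy-14,15,16-trinor-ent-labdan-6-one (oxygen anti to C20) | c1ccccc1COCCC[C@H]2[C@]3(C)CCC[C@](C)(CO[Si](C)(C)C(C)(C)C)[C@H]3C(=O)[C@@H]4O[C@]24C | intermediate
18 | 13-(benzyloxy)-18-[(tert-butyldimethylsilyl)oxy]-8-hydroxy-14,15,16-trinor-ent-labdan-6-one | c1ccccc1COCCC[C@H]2[C@]3(C)CCC[C@](C)(CO[Si](C)(C)C(C)(C)C)[C@H]3C(=O)C[C@]2(C)O | intermediate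
19 | 18-[(tert-butyldimethylsilyl)oxy]-14,15,16-trinor-ent-labdane-6,8,13-triol | OCCC[C@H]1[C@]2(C)CCC[C@](C)(CO[Si](C)(C)C(C)(C)C)[C@H]2[C@H](O)C[C@]1(C)O | intermediate
20 | 18-[(tert-butyldimethylsilyl)oxy]-6,8-dihydroxy-14,15,16-trinor-ent-labdan-13-al | O=CCC[C@H]1[C@]2(C)CCC[C@](C)(CO[Si](C)(C)C(C)(C)C)[C@H]2[C@H](O)C[C@]1(C)O | intermediate (not isolated)
21 | 18-[(tert-butyldimethylsilyl)oxy]-8,13-epoxy-14,15,16-trinor-ent-labdane-6,13-diol (lactol, both anomers) | OC1CC[C@H]2[C@]3(C)CCC[C@](C)(CO[Si](C)(C)C(C)(C)C)[C@H]3[C@H](O)C[C@]2(C)O1 | intermediate
22 | 18-[(tert-butyldimethylsilyl)oxy]-15,16-dinor-ent-labd-13-yne-6,8-diol | C#CCC[C@H]1[C@]2(C)CCC[C@](C)(CO[Si](C)(C)C(C)(C)C)[C@H]2[C@H](O)C[C@]1(C)O | intermediate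
23 | 18-[(tert-butyldimethylsilyl)oxy]-ent-labda-13(16),14-diene-6,8-diol | C=CC(=C)CC[C@H]1[C@]2(C)CCC[C@](C)(CO[Si](C)(C)C(C)(C)C)[C@H]2[C@H](O)C[C@]1(C)O | intermediate
24 | 18-[(tert-butyldimethylsilyl)oxy]-8-hydroxy-ent-labda-13(16),14-dien-6-yl acetate | C=CC(=C)CC[C@H]1[C@]2(C)CCC[C@](C)(CO[Si](C)(C)C(C)(C)C)[C@H]2[C@H](OC(C)=O)C[C@]1(C)O | intermediate
25 | 8,18-dihydroxy-ent-labda-13(16),14-dien-6-yl acetate | C=CC(=C)CC[C@H]1[C@]2(C)CCC[C@](C)(CO)[C@H]2[C@H](OC(C)=O)C[C@]1(C)O | target

## Step count and least certain steps

Total: 17 steps. Longest linear sequence: 16 steps (steps 1–5 and 7–17); step 6 is the one-step side branch.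

Step 8 (key step, proposed new method). The most likely failure is inefficient photocycloaddition. The triplet of an open-chain silyloxy enone can relax by rotation about its double bond before it reaches the alkene. The tertiary 1,4-diradical may also transfer a hydrogen from C20 or C1 to C9 instead of closing the crowded C9–C10 bond. A crossed addition (C6 to C10) through an eight-membered arrangement is a further possibility. In the base stage, long contact could epimerize C9 through the dienolate. The fallback uses the established intermolecular de Mayo reaction; it sets out from 6 and 9 and returns at 15. A cyclohexane solution of alcohol 6 and an excess of 9, whose hydrogen-bonded enol is the classical chromophore, is irradiated through Pyrex. This should give the free cyclobutanol F1, which opens by retro-aldol as it forms to diketone 13; KOH in MeOH then gives 15 as in step 8. This variant gives up the linker, so orientation and face would rest only on a hydrogen bond from the C18 hydroxyl to a dione oxygen, and regioisomers and the C10 epimer would have to be separated at 15.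

Step 1. The enantioselectivity of a methylation (a small electrophile) under phase transfer may be insufficient, and no later intermediate offers a diastereomeric purification. The fallback sets out from 1 and returns at 2. Condensation of 1 with tert-butyl (S)-valinate gives the enamino ester F2. Its lithium aza-enolate (LiN(iPr)2, toluene or THF, −78 °C) is methylated with MeI to the imine F3, and mild aqueous acid returns 2 and the amino ester. The sense of this auxiliary-controlled alkylation depends on solvent and both valine antipodes are available.

Step 10. Conjugate addition of hydroperoxide to a β,β-disubstituted enone next to the quaternary C10 may be slow, which would give the alkaline medium time to epimerize C9 or C5. The fallback sets out from 16 and returns at 18, bypassing 17. Copper-catalysed conjugate borylation (CuCl, 1,2-bis(diphenylphosphino)benzene, NaOtBu, bis(pinacolato)diboron, MeOH, THF) should add boron to C8 on the face anti to C20, giving the β-boryl ketone F4. Oxidation with NaBO3 proceeds with retention and gives the 8-hydroxy ketone 18 directly.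

Step 12. The β-hydroxy ketone may undergo retro-aldol cleavage or β-elimination as its alkoxide in the strongly basic medium before electron transfer is complete; incomplete debenzylation is the second risk. The fallback sets out from 18 and returns at 19. The tertiary hydroxyl is masked as its trimethylsilyl ether F5 (1-(trimethylsilyl)imidazole, CH2Cl2), so that no β-alkoxide can form. F5 is reduced with Li in NH3 as before, and the labile tertiary silyl ether is removed in a mildly acidic methanolic work-up, giving 19.

Step 13. Over-oxidation of the lactol to the lactone, or a mixture of alcohol, lactol and lactone, is likely if the second oxidation is not much slower than the first. The fallback sets out from 19 and returns at 21. An excess of PhI(OAc)2 with TEMPO drives the oxidation fully to the δ-lactone F6, and iBu2AlH (CH2Cl2, −78 °C, one extra equivalent for the C6 hydroxyl) reduces it back to lactol 21.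

## Further compounds

F1 | step 8 | free cyclobutanol photoadduct of 6 and 9: cyclobutane C5–C6–C9–C10 cis-fused to ring A, C6 with OH and CH3, C9 with acetyl and 3-(benzyloxy)propyl (C6, C9 not fixed) | C[C@@]12CCC[C@](C)(CO)[C@@H]1C(C)(O)C2(CCCOCc3ccccc3)C(C)=O
F2 | step 1 | tert-butyl 2-{[(2S)-1-tert-butoxy-3-methyl-1-oxobutan-2-yl]amino}cyclohex-1-ene-1-carboxylate | CC(C)[C@H](NC1=C(C(=O)OC(C)(C)C)CCCC1)C(=O)OC(C)(C)C
F3 | step 1 | tert-butyl (1S)-2-{[(2S)-1-tert-butoxy-3-methyl-1-oxobutan-2-yl]imino}-1-methylcyclohexane-1-carboxylate | CC(C)[C@H](N=C1CCCC[C@]1(C)C(=O)OC(C)(C)C)C(=O)OC(C)(C)C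
F4 | step 10 | 13-(benzyloxy)-18-[(tert-butyldimethylsilyl)oxy]-8-(4,4,5,5-tetramethyl-1,3,2-dioxaborolan-2-yl)-14,15,16-trinor-ent-labdan-6-one (boron anti to C20) | c1ccccc1COCCC[C@H]2[C@]3(C)CCC[C@](C)(CO[Si](C)(C)C(C)(C)C)[C@H]3C(=O)C[C@]2(C)B4OC(C)(C)C(C)(C)O4
F5 | step 12 | 13-(benzyloxy)-18-[(tert-butyldimethylsilyl)oxy]-8-[(trimethylsilyl)oxy]-14,15,16-trinor-ent-labdan-6-one | c1ccccc1COCCC[C@H]2[C@]3(C)CCC[C@](C)(CO[Si](C)(C)C(C)(C)C)[C@H]3C(=O)C[C@]2(C)O[Si](C)(C)C
F6 | step 13 | 18-[(tert-butyldimethylsilyl)oxy]-6-hydroxy-14,15,16-trinor-ent-labdan-13,8-olide (δ-lactone) | O=C1CC[C@H]2[C@]3(C)CCC[C@](C)(CO[Si](C)(C)C(C)(C)C)[C@H]3[C@H](O)C[C@]2(C)O1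
A1 | alternative 1 | trans-decalin silyl enol ether aldehyde (C4 gem-diester, C6=C7 silyl enol ether, C8 methyl, C9 formyl, C10 methyl) | O=C[C@H]1[C@]2(C)CCCC(C(=O)OC)(C(=O)OC)[C@H]2C(O[Si](C)(C)C(C)(C)C)=C[C@H]1C
A2 | alternative 1 | dimethyl 2-[(1Z,3E)-2-{[tert-butyl(dimethyl)silyl]oxy}penta-1,3-dien-1-yl]-2-[(4E)-4-methyl-6-oxohex-4-en-1-yl]propanedioate | O=C/C=C(C)/CCCC(C(=O)OC)(C(=O)OC)/C=C(O[Si](C)(C)C(C)(C)C)/C=C/C
A3 | alternative 2 | bicyclic silyl dienol ether aldehyde with quaternary C10 | O=CC1=C(C)CC(O[Si](C)(C)C(C)(C)C)=C2C(C(=O)OC)(C(=O)OC)CCC[C@@]12C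
A4 | alternative 2 | dimethyl 2-(1-{[tert-butyl(dimethyl)silyl]oxy}ethenyl)-3-methylcyclohex-2-ene-1,1-dicarboxylate | C=C(O[Si](C)(C)C(C)(C)C)C1=C(C)CCCC1(C(=O)OC)C(=O)OC
A5 | alternative 2 | but-2-ynal | CC#CC=O
A6 | alternative 3 | bicyclic 18-ol, 6-silyl ether, 8(17)-alkene with 4-methoxybenzyl-protected C13 alcohol | COc1ccc(cc1)COCCC[C@H]2[C@]3(C)CCC[C@](C)(CO)[C@H]3[C@H](O[Si](C)(C)C(C)(C)C)CC2=C
A7 | alternative 3 | open-chain (E,E)-epoxy diene: 2-methyloxirane at C4/C18, C5=C10 and C8=C9 alkenes, silyloxy at C6, 4-methoxybenzyl ether at C13 (oxirane carbon not defined) | COc1ccc(cc1)COCCC/C=C(C)/C[C@@H](O[Si](C)(C)C(C)(C)C)/C=C(C)/CCCC2(C)CO2
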